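**Remark on the chemistry (assumption):** germacrone (1) and (R)-2-methylbutanoic acid (7) are taken as commercially available. The hand of the chiral acid in step 1 that delivers the (5R,10R) series would be fixed by a screening run with both catalyst antipodes.

**Atom numbering:** eudesmane numbering (ring A = C1–C5, C10; ring B = C5–C10; C11–C13 isopropylidene; C14 on C10; C15 on C4; C2′ = α-carbon of the butanoate).

**Compound numbers used throughout:** 1 germacrone; 2 eudesm-4-yl cation (not isolated); 3 Δ3-dienone; 4 3α,4α-diol; 5 4α-hydroxy-3-ketone; 6 3β,4α-diol; 7 (R)-2-methylbutanoic acid; 8 C3 mono-ester; 9 target.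

## Analysis of the target

- Target 9 is a trans-fused decalin. Ring A (C1–C5, C10) carries the 3β-[(R)-2-methylbutanoyloxy] group and the 4α-acetoxy/4β-methyl carbinol. Ring B (C5–C10) carries the C8 ketone conjugated with the exocyclic C7=C11 isopropylidene. C10 is quaternary (10β-CH3).
- It has four ring stereocentres, C3 (S), C4 (S), C5 (R), C10 (R), and one in the side chain, C2′ (R). 10β-CH3 and 5α-H define the trans fusion, the 4β-CH3 is axial and 1,3-diaxial to the 10β-CH3, and both oxygens (3β, 4α) are equatorial.
- This trans-diequatorial 3,4-diol is the awkward element. Syn-dihydroxylation of a Δ3 alkene gives the cis diol and epoxide opening gives the diaxial isomer, so C3 and C4 cannot both be set by one alkene addition.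
- The two vicinal oxygens carry different acyl groups, one on a hindered tertiary carbinol. Acyl migration, E1 loss of the tertiary acetate and epimerisation at C2′ are the sensitive points.
- The α-isopropylidene ketone of ring B is prone to conjugate reduction, deconjugation and enolisation at C9. Its 7(11)-en-8-one pattern is poorly served by annulation chemistry, which leaves C8 as an unactivated CH2.
- The feature that invites the key move is the C5–C10 ring-fusion bond. Without it, C1–C10 form a cyclodecadiene whose C7=C11/C8=O unit and methyl-bearing C4 and C10 are exactly those of germacrone (1). Target 9 is therefore 1 plus one transannular bond and two oxygens at C3/C4, as in the presumed biosynthesis.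
- The difficulty is that 1 has no stereocentre, so the absolute configuration at C5/C10 has to be created in the cyclisation itself.

## Retrosynthetic reasoning

**9 ⇒ 8 (acetyl C–O bond at O4).** The tertiary acetate is removed first because it is the most labile group and the hardest acylation. With the C3 ester already in place, the only free hydroxyl of 8 is the tertiary one, and migration of the secondary ester onto it is uphill. The forward step must acetylate a hindered tertiary alcohol without E1 loss or acyl scrambling.

**8 ⇒ 6 + 7 (acyl C–O bond at O3).** The chiral side chain is attached as the intact acid 7. Diol 6 differentiates its two hydroxyls on its own, secondary equatorial against tertiary. The forward esterification must not epimerise C2′.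

**6 ⇒ 5 (C3–H bond).** The trans-diequatorial diol is traced to the 4α-hydroxy-3-ketone, because hydride delivery along the axial α trajectory, directed by the 4α-OH and not opposed by the axial 4β-CH3, gives the 3β alcohol. The forward reduction must leave the C8 enone alone.

**5 ⇒ 4 (oxidation level at C3).** Syn-dihydroxylation sets C4 correctly but C3 as the wrong epimer, so a redox inversion at C3 is accepted. The forward oxidation must convert the secondary alcohol of a 1,2-diol without cleaving the C3–C4 bond.

**4 ⇒ 3 (C3–O and C4–O bonds).** Both oxygens come from one syn addition to the Δ3 alkene on the α face, opposite the axial 10β-CH3. This fixes the quaternary carbinol C4 (4α-O, 4β-CH3) relative to C5/C10. The electron-poor tetrasubstituted C7=C11 must stay untouched.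

**3 ⇒ 1 (C5–C10 bond).** Cutting the ring-fusion bond opens both rings at once to the ten-membered ring of 1, which already holds the complete ring-B functionality (C7=C11, C8=O) and every carbon of 9 except the acyl groups. A cut through ring A alone (C4–C5/C1–C10) would leave the ring-B oxidation pattern to be built. The forward reaction is a proton-initiated transannular cyclisation that must form C5–C10, set C5 and C10 in the (5R,10R) sense from an achiral substrate, and end by loss of H-3.

## Alternatives that were turned down

**Alternative 1:** the textbook cut through ring A at C4–C5 and C1–C10 (Robinson annulation).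
- Forward: (2S,5S)-dihydrocarvone A1 and pent-1-en-3-one A2 would give, by Michael addition cis to the isopropenyl group and aldol condensation, (7S,10S)-eudesma-4,11-dien-3-one A3. Dissolving-metal reduction with enolate trapping and Rubottom oxidation would then set 5α-H and the 4α-hydroxy-3-ketone.
- Turned down: ring B of A3 is at the wrong oxidation pattern. C8 is a plain CH2 and C7 carries an isopropenyl group, so the end game needs alkene isomerisation to C7=C11 and an allylic oxidation that must choose C8 over C6. Both are allylic CH2 groups of the same tetrasubstituted alkene, with no structural bias. The chiral-pool stereocentre at C7 is destroyed, and the count exceeds ten steps.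

**Alternative 2:** the same C5–C10 cut, but on a substrate that already carries the C3 ester.
- Forward: acid in acetic acid would cyclise (3S)-3-[(2R)-2-methylbutanoyloxy]germacra-1(10),4,7(11)-trien-8-one A4 with anti capture of acetate at C4, giving 9 directly with C4, C5 and C10 set from C3.
- Turned down: there is no defensible way to oxygenate C3 of 1. C3–H is the least activated allylic position, and C9, C6, C14 and C15 compete. A de novo synthesis of the ten-membered trienone (nickel/chromium-mediated macrocyclisation or the like) would cost more than ten steps before the key step. A4 is also a 3-acyloxy-1,5-diene open to Cope rearrangement, and its ester can participate at the C4 cation and scramble the acyl groups.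

**Alternative 3:** cut of the C3–C4 bond (ring A closed by reductive carbonyl coupling).
- Forward: samarium(II)-mediated ketyl–aldehyde coupling of 3-[(1R,2R)-2-acetyl-1-methyl-5-oxo-4-(propan-2-ylidene)cyclohexyl]propanal A5 would form the diol and both carbinol centres in one step.
- Turned down: the chelated samarium diolate leads to the cis diol, not the required trans-diequatorial one. The reagent also reduces the C7=C11–C8=O enone. A5 needs an asymmetric construction of quaternary C10 next to an epimerisable C5 and is itself about eight steps away.

Key step: step 1

## Route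

**Step 1**
Reactants: 1 germacrone, (3E,7E)-3,7-dimethyl-10-(propan-2-ylidene)cyclodeca-3,7-dien-1-one
Product: 3 (5R,10R)-eudesma-3,7(11)-dien-8-one, via eudesm-4-yl cation 2 (not isolated)
Conditions: chiral confined imidodiphosphorimidate (IDPi) Brønsted acid (5 mol%), CHCl3, 0 °C → rt
Reagents that add atoms: none
Why: Proposed new method: the confined chiral Brønsted acid transfers its proton to C1 of the C1=C10 alkene of 1 in the crossed conformation, the C4=C5 π bond attacks C10 across the ring in the same event (C5–C10 bond), and the ion pair of cation 2 collapses by loss of the axial H-3α to the anion, which regenerates the acid. The closest known reaction types are the transannular cyclisation of germacra-1(10),4-dienes to eudesmanes with achiral acids and the enantioselective proton-initiated polyene cyclisations and cation rearrangements run with chiral Lewis acid-assisted or IDPi Brønsted acids; new is the use of such an acid on a macrocyclic diene whose only chirality is conformational. The one new bond closes both rings, ring A (C1–C5, C10) in a 6-endo-trig and ring B (C5–C10) in a 6-exo-trig sense with respect to the C4=C5 nucleophile. The relative configuration (10β-CH3, 5α-H, trans fusion) is fixed by the substrate, because both E alkenes react by anti addition from the chair–chair crossed conformer. The absolute configuration (5R,10R) is fixed by the catalyst, which has to protonate the outer face of C1=C10 in only one of the two enantiomeric planar-chiral conformers of 1; these interconvert by ring inversion, so the step is run as a dynamic kinetic resolution at a temperature at which inversion should outrun protonation. Site selectivity (C1=C10 before C4=C5, no reaction at the electron-poor C7=C11) follows from the tertiary C10 cation forming with transannular π participation. Regioselectivity of the termination (H-3 and not H-15 or H-5) relies on the anion resting on the α face at the periphery of ring A, where H-3α is aligned with the empty orbital at C4 while H-5α is buried at the ring fusion and C15 lies on the far β face.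

**Step 2**
Reactants: 3 (5R,10R)-eudesma-3,7(11)-dien-8-one
Product: 4 (3R,4S,5R,10R)-3,4-dihydroxyeudesm-7(11)-en-8-one (3α,4α-diol, 4β-CH3)
Conditions: OsO4 (cat.), NMO, acetone/H2O, rt
Reagents that add atoms: osmium tetroxide O=[Os](=O)(=O)=O; N-methylmorpholine N-oxide C[N+]1([O-])CCOCC1; water O
Why: Upjohn dihydroxylation; the osmium reagent adds syn to the electron-rich trisubstituted C3=C4 from the α face, away from the axial 10β-CH3 that sits 1,3 to C4, which sets C4 (4α-O, 4β-CH3) as in 9 and C3 as the 3α epimer; the tetrasubstituted, electron-poor C7=C11 should not react.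

**Step 3**
Reactants: 4 (3R,4S,5R,10R)-3,4-dihydroxyeudesm-7(11)-en-8-one
Product: 5 (4S,5R,10R)-4-hydroxyeudesm-7(11)-ene-3,8-dione
Conditions: IBX, DMSO, rt
Reagents that add atoms: none
Why: IBX oxidation of a 1,2-diol stops at the α-ketol without glycol C–C cleavage; only the axial secondary C3–OH can be oxidised, and no stereocentre is at risk (C4 is fully substituted, C5 is not α to the new ketone).

**Step 4**
Reactants: 5 (4S,5R,10R)-4-hydroxyeudesm-7(11)-ene-3,8-dione
Product: 6 (3S,4S,5R,10R)-3,4-dihydroxyeudesm-7(11)-en-8-one (3β,4α-diol)
Conditions: Me4NBH(OAc)3, MeCN/AcOH, −20 °C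
Reagents that add atoms: none
Why: Hydroxyl-directed triacetoxyborohydride reduction (Evans–Saksena type); the 4α-OH exchanges onto boron and hydride reaches C3 along the axial α trajectory, the β face being shielded by the axial 4β-CH3, so the equatorial 3β alcohol trans to the 4α oxygen should form; the reagent does not reduce the conjugated C8 ketone, which has no hydroxyl to direct it.

**Step 5**
Reactants: 6 (3S,4S,5R,10R)-3,4-dihydroxyeudesm-7(11)-en-8-one; 7 (R)-2-methylbutanoic acid
Product: 8 (3S,4S,5R,10R)-4-hydroxy-3-[(2R)-2-methylbutanoyloxy]eudesm-7(11)-en-8-one
Conditions: DIC, DMAP (cat.), CH2Cl2, 0 °C → rt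
Reagents that add atoms: none
Why: Steglich esterification; only the secondary equatorial C3–OH is acylated, the tertiary C4–OH is inert under these conditions, and carbodiimide activation with catalytic DMAP at low temperature should leave C2′ of 7 unchanged.

**Step 6**
Reactants: 8 (3S,4S,5R,10R)-4-hydroxy-3-[(2R)-2-methylbutanoyloxy]eudesm-7(11)-en-8-one
Product: 9 (3S,4S,5R,10R)-4-acetoxy-3-[(2R)-2-methylbutanoyloxy]eudesm-7(11)-en-8-one (CNP0111007.1)
Conditions: Ac2O, Sc(OTf)3 (cat.), MeCN, −20 °C
Reagents that add atoms: acetic anhydride CC(=O)OC(C)=O
Why: Lewis acid-catalysed acylation of a tertiary alcohol with an anhydride; the 4α-OH is equatorial and accessible, and the low temperature should suppress E1 loss of the tertiary oxygen and 1,2-acyl migration, so both esters stay on their oxygens.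

## Compound list

1 | germacrone, (3E,7E)-3,7-dimethyl-10-(propan-2-ylidene)cyclodeca-3,7-dien-1-one | C/C1=C\CC/C(C)=C/CC(=C(C)C)C(=O)C1 | starting material
2 | (5S,10R)-8-oxoeudesm-7(11)-en-4-yl cation (ion pair with the catalyst anion) | C[C+]1CCC[C@]2(C)CC(=O)C(=C(C)C)C[C@@H]12 | intermediate (not isolated)
3 | (5R,10R)-eudesma-3,7(11)-dien-8-one | CC1=CCC[C@]2(C)CC(=O)C(=C(C)C)C[C@@H]12 | intermediate
4 | (3R,4S,5R,10R)-3,4-dihydroxyeudesm-7(11)-en-8-one | O[C@@H]1CC[C@]2(C)CC(=O)C(=C(C)C)C[C@H]2[C@]1(C)O | intermediate
5 | (4S,5R,10R)-4-hydroxyeudesm-7(11)-ene-3,8-dione | O=C1CC[C@]2(C)CC(=O)C(=C(C)C)C[C@H]2[C@]1(C)O | intermediate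
6 | (3S,4S,5R,10R)-3,4-dihydroxyeudesm-7(11)-en-8-one | O[C@H]1CC[C@]2(C)CC(=O)C(=C(C)C)C[C@H]2[C@]1(C)O | intermediate
7 | (R)-2-methylbutanoic acid | CC[C@@H](C)C(=O)O | starting material
8 | (3S,4S,5R,10R)-4-hydroxy-3-[(2R)-2-methylbutanoyloxy]eudesm-7(11)-en-8-one | CC[C@@H](C)C(=O)O[C@H]1CC[C@]2(C)CC(=O)C(=C(C)C)C[C@H]2[C@]1(C)O | intermediate
9 | (3S,4S,5R,10R)-4-acetoxy-3-[(2R)-2-methylbutanoyloxy]eudesm-7(11)-en-8-one | CC[C@@H](C)C(=O)O[C@H]1CC[C@]2(C)CC(=O)C(=C(C)C)C[C@H]2[C@]1(C)OC(C)=O | target

## Step count and least certain steps

Total step count: 6. Longest linear sequence: 6 (1 → 3 → 4 → 5 → 6 → 8 → 9).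

**Step 1 (key step, proposed new method).**
- What may go wrong: the enantiofacial discrimination may be weak, because the chiral anion has to tell apart two conformer enantiomers of a hydrocarbon-like diene. Ring inversion may be too slow relative to protonation, so that both conformers cyclise. Proton loss from cation 2 may occur at C15 or C5 instead of C3. The product alkene may migrate under the acid, or C1=C10 may move into conjugation before cyclisation.
- Fallback (known chemistry, sets out from 1, returns at 8): 1 is cyclised with an achiral acid (p-TsOH, CH2Cl2), the established transannular reaction, and the Δ3 isomer is separated from alkene isomers on silver nitrate-impregnated silica. This gives 3 together with its enantiomer (5S,10S)-eudesma-3,7(11)-dien-8-one F1. Steps 2–4 on the racemate give, beside 4, 5 and 6, the enantiomeric (3S,4R,5S,10S)-3,4-dihydroxyeudesm-7(11)-en-8-one F2, (4R,5S,10S)-4-hydroxyeudesm-7(11)-ene-3,8-dione F3 and (3R,4R,5S,10S)-3,4-dihydroxyeudesm-7(11)-en-8-one F4. Esterification with enantiopure 7 as in step 5 then gives 8 and the diastereomeric (3R,4R,5S,10S)-4-hydroxy-3-[(2R)-2-methylbutanoyloxy]eudesm-7(11)-en-8-one F5, which should be separable by chromatography or crystallisation. The price is half of the material.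

**Step 6.**
- What may go wrong: 1,2-acyl migration through a trans-fused orthoester followed by fast acetylation of the freed secondary hydroxyl would exchange the two ester positions. Ionisation of the tertiary C4–O bond would lead to elimination.
- Fallback (sets out from 5, returns at 9): the order of the acylations is reversed. The tertiary α-ketol hydroxyl of 5 is acetylated (Ac2O, DMAP) to (4S,5R,10R)-4-acetoxyeudesm-7(11)-ene-3,8-dione F6. The activated C3 ketone is reduced by axial hydride delivery (NaBH4, MeOH/CH2Cl2, −78 °C, acidic quench) to (3S,4S,5R,10R)-4-acetoxy-3-hydroxyeudesm-7(11)-en-8-one F7. F7 is esterified at once with 7 (DIC, DMAP) to 9 before the acetyl group can move to O3.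

**Step 4.**
- What may go wrong: exchange of the hindered tertiary hydroxyl onto boron may be slow, giving incomplete conversion. Forcing the reaction with stronger hydrides would cause reduction of the C8 enone and loss of facial control.
- Fallback (sets out from 5, returns at 6; no new compound, F0): catalyst-controlled asymmetric transfer hydrogenation of the α-hydroxy ketone with a Ru–TsDPEN complex and HCO2H/Et3N. This is selective for C=O over C=C, and the ligand antipode would be matched to the substrate's preference for the (3S) alcohol.

**Step 3.**
- What may go wrong: oxidative cleavage of the C3–C4 glycol, or α-ketol rearrangement of the product on prolonged exposure.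
- Fallback (sets out from 3, returns at 5; no new compound, F0): direct Ru-catalysed ketohydroxylation of the Δ3 alkene (RuCl3 cat., Oxone, NaHCO3, EtOAc/MeCN/H2O). This delivers the α-ketol in one operation from the α face and bypasses 4.

## Further compounds

F1 | step 1 | (5S,10S)-eudesma-3,7(11)-dien-8-one | CC1=CCC[C@@]2(C)CC(=O)C(=C(C)C)C[C@H]12
F2 | step 1 | (3S,4R,5S,10S)-3,4-dihydroxyeudesm-7(11)-en-8-one | O[C@H]1CC[C@@]2(C)CC(=O)C(=C(C)C)C[C@@H]2[C@@]1(C)O
F3 | step 1 | (4R,5S,10S)-4-hydroxyeudesm-7(11)-ene-3,8-dione | O=C1CC[C@@]2(C)CC(=O)C(=C(C)C)C[C@@H]2[C@@]1(C)O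
F4 | step 1 | (3R,4R,5S,10S)-3,4-dihydroxyeudesm-7(11)-en-8-one | O[C@@H]1CC[C@@]2(C)CC(=O)C(=C(C)C)C[C@@H]2[C@@]1(C)O
F5 | step 1 | (3R,4R,5S,10S)-4-hydroxy-3-[(2R)-2-methylbutanoyloxy]eudesm-7(11)-en-8-one | CC[C@@H](C)C(=O)O[C@@H]1CC[C@@]2(C)CC(=O)C(=C(C)C)C[C@@H]2[C@@]1(C)O
F6 | step 6 | (4S,5R,10R)-4-acetoxyeudesm-7(11)-ene-3,8-dione | O=C1CC[C@]2(C)CC(=O)C(=C(C)C)C[C@H]2[C@]1(C)OC(C)=O
F7 | step 6 | (3S,4S,5R,10R)-4-acetoxy-3-hydroxyeudesm-7(11)-en-8-one | O[C@H]1CC[C@]2(C)CC(=O)C(=C(C)C)C[C@H]2[C@]1(C)OC(C)=O
F0 | step 4 | none | none
F0 | step 3 | none | none
A1 | alternative 1 | (2S,5S)-dihydrocarvone, (2S,5S)-2-methyl-5-(prop-1-en-2-yl)cyclohexan-1-one | C[C@H]1CC[C@@H](CC1=O)C(C)=C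
A2 | alternative 1 | pent-1-en-3-one | CCC(=O)C=C
A3 | alternative 1 | (7S,10S)-eudesma-4,11-dien-3-one | CC1=C2C[C@@H](C(C)=C)CC[C@@]2(C)CCC1=O
A4 | alternative 2 | (3S)-3-[(2R)-2-methylbutanoyloxy]germacra-1(10)E,4E,7(11)-trien-8-one | CC[C@@H](C)C(=O)O[C@H]1C/C=C(C)/CC(=O)C(=C(C)C)C/C=C1\C
A5 | alternative 3 | 3-[(1R,2R)-2-acetyl-1-methyl-5-oxo-4-(propan-2-ylidene)cyclohexyl]propanal | O=CCC[C@]1(C)CC(=O)C(=C(C)C)C[C@H]1C(C)=O
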